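**Retrosynthetic overview**

- Ring B of the target is cut at C4a–C4, C4–C3 and O1–C2. All three bonds come from one palladium-catalysed carbonylative annulation of 2-iodo-5-methoxybenzene-1,3-diol, carbon monoxide and an (R)-configured C11 terminal alkyne.
- Feature used: in ring B (O1, C2, C3, C4, C4a, C8a) the carbonyl carbon C4 lies between aryl carbon C4a and the C3–C2 unit, and the oxygens on C8a and C5 are equivalent in the iodoresorcinol (iodine between two OH, OMe para), so ring A poses no regiochemical question.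
- Iodoresorcinol: one bicarbonate-buffered iodination of 5-methoxyresorcinol. Alkyne: non-8-enoic acid → tert-butyl ester → epoxide → hydrolytic kinetic resolution (sets C8, the later C2') → silylacetylide opening → C-desilylation → TBS ether.
- Ring order: ring A is purchased, ring B closes in the key step, and aqueous trifluoroacetic acid then frees the alcohol and the acid.

Key step: step 8

Remark: the epoxide recovered in step 4 is taken as (R) from the established sense of the hydrolytic kinetic resolution of alkyl oxiranes with the (R,R)-cobalt complex; the (S,S)-complex would give the antipode.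

**Route**

Step 1
Reactants: 1 5-methoxybenzene-1,3-diol
Product: 2 2-iodo-5-methoxybenzene-1,3-diol
Conditions: I2 (1.0 equiv), NaHCO3 (1.1 equiv), THF/H2O (1:1), 0 °C; Na2S2O3 quench, neutral work-up
Reagents that add atoms: iodine, II
Why: Electrophilic aromatic iodination of the resorcinol monoanion under kinetic, bicarbonate-buffered conditions should place iodine on the carbon between the two hydroxyls (also para to OMe), as it does for resorcinol and 5-alkylresorcinols, and the acid-free work-up avoids iodine migration on this electron-rich ring.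

Step 2
Reactants: 3 non-8-enoic acid
Product: 4 tert-butyl non-8-enoate
Conditions: tert-butyl 2,2,2-trichloroacetimidate (2 equiv), cyclohexane/CH2Cl2, rt
Reagents that add atoms: tert-butyl 2,2,2-trichloroacetimidate, CC(C)(C)OC(=N)C(Cl)(Cl)Cl
Why: Trichloroacetimidate tert-butylation, in which the acid protonates the imidate and the carboxylate captures the tert-butyl cation, leaves the terminal alkene untouched.

Step 3
Reactants: 4 tert-butyl non-8-enoate
Product: 5 tert-butyl 7-(oxiran-2-yl)heptanoate (racemic)
Conditions: mCPBA (1.3 equiv), NaHCO3, CH2Cl2, 0 °C → rt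
Reagents that add atoms: mCPBA, OOC(=O)c1cccc(Cl)c1
Why: Prilezhaev epoxidation of the only alkene; the ester is inert and the new centre C8 forms racemic, to be resolved in step 4.

Step 4
Reactants: 5 tert-butyl 7-(oxiran-2-yl)heptanoate (racemic)
Product: 6 tert-butyl 7-[(2R)-oxiran-2-yl]heptanoate
Conditions: (R,R)-(salen)Co(OAc) [salen = N,N'-bis(3,5-di-tert-butylsalicylidene)cyclohexane-1,2-diamine dianion; trivalent cobalt] (0.5 mol%), H2O (0.55 equiv), THF, 0 °C → rt
Reagents that add atoms: none
Why: Jacobsen hydrolytic kinetic resolution: the chiral cobalt salen complex hydrolyses the (S)-oxirane at its terminal carbon much faster than the (R)-oxirane, so C8 is set by catalyst control and the remaining (R)-epoxide is separated from the polar diol.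

Step 5
Reactants: 6 tert-butyl 7-[(2R)-oxiran-2-yl]heptanoate; 7 ethynyltrimethylsilane
Product: 9 tert-butyl (8R)-8-hydroxy-11-(trimethylsilyl)undec-10-ynoate, via lithium (trimethylsilyl)acetylide 8 (not isolated)
Conditions: 7 (2.0 equiv), n-BuLi (1.9 equiv), THF, −78 °C; BF3·OEt2 (1.9 equiv); then 6, −78 °C; NH4Cl aq
Reagents that add atoms: none
Why: Yamaguchi–Hirao alkynylation: the BF3-activated oxirane is opened by the acetylide in an SN2 reaction at the unsubstituted carbon C9, so C8 keeps its configuration (still R, the priority order being unchanged), and the tert-butyl ester is not attacked at −78 °C.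

Step 6
Reactants: 9 tert-butyl (8R)-8-hydroxy-11-(trimethylsilyl)undec-10-ynoate
Product: 10 tert-butyl (8R)-8-hydroxyundec-10-ynoate
Conditions: K2CO3 (0.3 equiv), MeOH, rt
Reagents that add atoms: none
Why: Base-catalysed methanolysis of the alkynyl C–Si bond (protodesilylation) frees the terminal alkyne, and a tert-butyl ester does not transesterify under these conditions.

Step 7
Reactants: 10 tert-butyl (8R)-8-hydroxyundec-10-ynoate
Product: 11 tert-butyl (8R)-8-[(tert-butyldimethylsilyl)oxy]undec-10-ynoate
Conditions: TBSCl (1.3 equiv), imidazole (2.5 equiv), DMF, rt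
Reagents that add atoms: tert-butyldimethylsilyl chloride, CC(C)(C)[Si](C)(C)Cl
Why: Corey silylation of the secondary alcohol, which masks it against capture of the aroylpalladium intermediate in the carbonylative step.

Step 8
Reactants: 2 2-iodo-5-methoxybenzene-1,3-diol; 11 tert-butyl (8R)-8-[(tert-butyldimethylsilyl)oxy]undec-10-ynoate (1.3 equiv); 12 carbon monoxide
Product: 15 tert-butyl (8R)-8-[(tert-butyldimethylsilyl)oxy]-9-(5-hydroxy-7-methoxy-4-oxo-4H-chromen-2-yl)nonanoate, via ynone 13 (not isolated), via enaminone 14 (not isolated)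
Conditions: PdCl2(PPh3)2 (5 mol%), CO (20 bar), Et2NH, 110 °C, autoclave
Reagents that add atoms: none
Why: Zerovalent palladium, formed in situ from PdCl2(PPh3)2, inserts into the C–I bond of 2, CO insertion gives an aroyl complex of divalent palladium, and amine-assisted alkynylation by 11 with reductive elimination forms C4a–C4 and C4–C3 in ynone 13. Diethylamine then adds to C2 of the ynone to give enaminone 14, and a phenol oxygen displaces the amine by addition–elimination, forming O1–C2. The closest known reaction is the copper-free carbonylative Sonogashira annulation of 2-iodophenols with terminal alkynes to chromones in diethylamine. Ring B (O1, C2, C3, C4, C4a, C8a) closes by 6-endo-trig attack on the enaminone, a net 6-endo-dig closure of the ynone, which excludes the 5-exo-dig route to an aurone. No stereocentre is formed, and C8 of the chain, insulated by the C9 methylene, is carried unchanged. The step needs carbonylation to outrun direct coupling, which CO pressure and the absence of copper should secure, and it needs no regiocontrol in ring A because the hydroxyls flanking the iodine are equivalent, the unused one becoming the hydrogen-bonded 5-OH.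

Step 9
Reactants: 15 tert-butyl (8R)-8-[(tert-butyldimethylsilyl)oxy]-9-(5-hydroxy-7-methoxy-4-oxo-4H-chromen-2-yl)nonanoate
Product: 16 penithochromone S, (8R)-8-hydroxy-9-(5-hydroxy-7-methoxy-4-oxo-4H-chromen-2-yl)nonanoic acid
Conditions: TFA/H2O (9:1), 0 °C → rt; evaporation
Reagents that add atoms: none
Why: Acidolysis: aqueous trifluoroacetic acid cleaves the tert-butyl ester through the tert-butyl cation (lost as isobutene, water as trap) and hydrolyses the secondary TBS ether, and since no bond to C8 is broken the (R) configuration is retained.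

**Compound list**

1 | 5-methoxybenzene-1,3-diol (5-methoxyresorcinol) | COc1cc(O)cc(O)c1 | starting material
2 | 2-iodo-5-methoxybenzene-1,3-diol | COc1cc(O)c(I)c(O)c1 | intermediate
3 | non-8-enoic acid | C=CCCCCCCC(=O)O | starting material
4 | tert-butyl non-8-enoate | C=CCCCCCCC(=O)OC(C)(C)C | intermediate
5 | tert-butyl 7-(oxiran-2-yl)heptanoate, racemic | CC(C)(C)OC(=O)CCCCCCC1CO1 | intermediate
6 | tert-butyl 7-[(2R)-oxiran-2-yl]heptanoate | CC(C)(C)OC(=O)CCCCCC[C@@H]1CO1 | intermediate
7 | ethynyltrimethylsilane | C#C[Si](C)(C)C | starting material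
8 | lithium (trimethylsilyl)acetylide | [Li]C#C[Si](C)(C)C | intermediate
9 | tert-butyl (8R)-8-hydroxy-11-(trimethylsilyl)undec-10-ynoate | C[Si](C)(C)C#CC[C@H](O)CCCCCCC(=O)OC(C)(C)C | intermediate
10 | tert-butyl (8R)-8-hydroxyundec-10-ynoate | C#CC[C@H](O)CCCCCCC(=O)OC(C)(C)C | intermediate
11 | tert-butyl (8R)-8-[(tert-butyldimethylsilyl)oxy]undec-10-ynoate | C#CC[C@H](O[Si](C)(C)C(C)(C)C)CCCCCCC(=O)OC(C)(C)C | intermediate
12 | carbon monoxide | [C-]#[O+] | starting material
13 | tert-butyl (8R)-8-[(tert-butyldimethylsilyl)oxy]-12-(2,6-dihydroxy-4-methoxyphenyl)-12-oxododec-10-ynoate | COc1cc(O)c(C(=O)C#CC[C@H](O[Si](C)(C)C(C)(C)C)CCCCCCC(=O)OC(C)(C)C)c(O)c1 | intermediate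
14 | tert-butyl (8R)-8-[(tert-butyldimethylsilyl)oxy]-10-(diethylamino)-12-(2,6-dihydroxy-4-methoxyphenyl)-12-oxododec-10-enoate (alkene geometry not defined) | COc1cc(O)c(C(=O)C=C(N(CC)CC)C[C@H](O[Si](C)(C)C(C)(C)C)CCCCCCC(=O)OC(C)(C)C)c(O)c1 | intermediate
15 | tert-butyl (8R)-8-[(tert-butyldimethylsilyl)oxy]-9-(5-hydroxy-7-methoxy-4-oxo-4H-chromen-2-yl)nonanoate | COc1cc(O)c2c(=O)cc(C[C@H](O[Si](C)(C)C(C)(C)C)CCCCCCC(=O)OC(C)(C)C)oc2c1 | intermediate
16 | penithochromone S, (8R)-8-hydroxy-9-(5-hydroxy-7-methoxy-4-oxo-4H-chromen-2-yl)nonanoic acid | COc1cc(O)c2c(=O)cc(C[C@H](O)CCCCCCC(=O)O)oc2c1 | target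

**Step count**

Total: 9 steps. Longest linear sequence: 8 steps (3 to 16 through steps 2 to 9).

**Steps most likely to fail, with fallbacks**

1. Step 8. Oxidative addition into the electron-rich, doubly ortho-substituted C–I bond may be slow, so that hydrodeiodination, capture of the aroylpalladium by diethylamine as an amide, or direct coupling without CO and 5-endo closure to a benzofuran could take over. The fallback builds the same three bonds without palladium; it sets out from 1 and 11 and comes back to the route at 16.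
   - Compound 1 would be protected with MOMCl/i-Pr2NEt (CH2Cl2, 0 °C → rt) as 1-methoxy-3,5-bis(methoxymethoxy)benzene F1.
   - n-BuLi (THF, 0 °C) should metalate the carbon between the two MOM ethers to give [4-methoxy-2,6-bis(methoxymethoxy)phenyl]lithium F2, which DMF formylates to 4-methoxy-2,6-bis(methoxymethoxy)benzaldehyde F3.
   - Alkyne 11 is deprotonated with n-BuLi (THF, −78 °C) to tert-butyl (8R)-8-[(tert-butyldimethylsilyl)oxy]-11-lithioundec-10-ynoate F4, which adds to F3 to give tert-butyl (8R)-8-[(tert-butyldimethylsilyl)oxy]-12-hydroxy-12-[4-methoxy-2,6-bis(methoxymethoxy)phenyl]dodec-10-ynoate F5 (both C12 epimers; the centre is removed next).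
   - MnO2 (CH2Cl2, rt) oxidises it to tert-butyl (8R)-8-[(tert-butyldimethylsilyl)oxy]-12-[4-methoxy-2,6-bis(methoxymethoxy)phenyl]-12-oxododec-10-ynoate F6.
   - Et2NH (EtOH, rt) adds to give tert-butyl (8R)-8-[(tert-butyldimethylsilyl)oxy]-10-(diethylamino)-12-[4-methoxy-2,6-bis(methoxymethoxy)phenyl]-12-oxododec-10-enoate F7.
   - TFA/H2O (9:1, 0 °C → rt) then removes both MOM groups, the TBS ether and the tert-butyl ester and closes ring B by O1–C2 addition–elimination, giving 16.

2. Step 1. Iodination may not stay at the carbon between the hydroxyls: attack at C4, double iodination, or iodine migration during isolation would erode the material. The fallback fixes the position by directed ortho-metalation and unmasks with fluoride, not acid; it sets out from 1 and comes back at 2.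
   - SEMCl/i-Pr2NEt (CH2Cl2, rt) gives 1-methoxy-3,5-bis{[2-(trimethylsilyl)ethoxy]methoxy}benzene F8.
   - n-BuLi (THF, 0 °C) lithiates between the two acetal oxygens to give (4-methoxy-2,6-bis{[2-(trimethylsilyl)ethoxy]methoxy}phenyl)lithium F9.
   - I2 (THF, −78 °C) gives 2-iodo-5-methoxy-1,3-bis{[2-(trimethylsilyl)ethoxy]methoxy}benzene F10.
   - TBAF (THF/DMPU, 60 °C) with a neutral buffered work-up should release 2.

3. Step 9. Strong protic acid acting on the freed C8 hydroxyl may cause dehydration toward the conjugated 2-alkenylchromone (the C9 hydrogens are vinylogously acidic), and the tert-butyl cation may alkylate ring A. The fallback unmasks in two orthogonal, non-protic stages; it sets out from 15 and comes back at 16.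
   - TMSOTf/2,6-lutidine (CH2Cl2, 0 °C) converts the tert-butyl ester, with the base taking up the proton and the TBS ether staying in place, into trimethylsilyl (8R)-8-[(tert-butyldimethylsilyl)oxy]-9-{7-methoxy-4-oxo-5-[(trimethylsilyl)oxy]-4H-chromen-2-yl}nonanoate F11.
   - Aqueous work-up at pH 5 hydrolyses this to (8R)-8-[(tert-butyldimethylsilyl)oxy]-9-(5-hydroxy-7-methoxy-4-oxo-4H-chromen-2-yl)nonanoic acid F12.
   - HF·pyridine (THF, 0 °C → rt) then removes the TBS group to give 16.

**Further compounds**

F1 | step 8 | 1-methoxy-3,5-bis(methoxymethoxy)benzene | COCOc1cc(OC)cc(OCOC)c1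
F2 | step 8 | [4-methoxy-2,6-bis(methoxymethoxy)phenyl]lithium | [Li]c1c(OCOC)cc(OC)cc1OCOC
F3 | step 8 | 4-methoxy-2,6-bis(methoxymethoxy)benzaldehyde | COCOc1cc(OC)cc(OCOC)c1C=O
F4 | step 8 | tert-butyl (8R)-8-[(tert-butyldimethylsilyl)oxy]-11-lithioundec-10-ynoate | [Li]C#CC[C@H](O[Si](C)(C)C(C)(C)C)CCCCCCC(=O)OC(C)(C)C
F5 | step 8 | tert-butyl (8R)-8-[(tert-butyldimethylsilyl)oxy]-12-hydroxy-12-[4-methoxy-2,6-bis(methoxymethoxy)phenyl]dodec-10-ynoate (C12 epimers) | COCOc1cc(OC)cc(OCOC)c1C(O)C#CC[C@H](O[Si](C)(C)C(C)(C)C)CCCCCCC(=O)OC(C)(C)C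
F6 | step 8 | tert-butyl (8R)-8-[(tert-butyldimethylsilyl)oxy]-12-[4-methoxy-2,6-bis(methoxymethoxy)phenyl]-12-oxododec-10-ynoate | COCOc1cc(OC)cc(OCOC)c1C(=O)C#CC[C@H](O[Si](C)(C)C(C)(C)C)CCCCCCC(=O)OC(C)(C)C
F7 | step 8 | tert-butyl (8R)-8-[(tert-butyldimethylsilyl)oxy]-10-(diethylamino)-12-[4-methoxy-2,6-bis(methoxymethoxy)phenyl]-12-oxododec-10-enoate | COCOc1cc(OC)cc(OCOC)c1C(=O)C=C(N(CC)CC)C[C@H](O[Si](C)(C)C(C)(C)C)CCCCCCC(=O)OC(C)(C)C
F8 | step 1 | 1-methoxy-3,5-bis{[2-(trimethylsilyl)ethoxy]methoxy}benzene | COc1cc(OCOCC[Si](C)(C)C)cc(OCOCC[Si](C)(C)C)c1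
F9 | step 1 | (4-methoxy-2,6-bis{[2-(trimethylsilyl)ethoxy]methoxy}phenyl)lithium | [Li]c1c(OCOCC[Si](C)(C)C)cc(OC)cc1OCOCC[Si](C)(C)C
F10 | step 1 | 2-iodo-5-methoxy-1,3-bis{[2-(trimethylsilyl)ethoxy]methoxy}benzene | COc1cc(OCOCC[Si](C)(C)C)c(I)c(OCOCC[Si](C)(C)C)c1
F11 | step 9 | trimethylsilyl (8R)-8-[(tert-butyldimethylsilyl)oxy]-9-{7-methoxy-4-oxo-5-[(trimethylsilyl)oxy]-4H-chromen-2-yl}nonanoate | COc1cc(O[Si](C)(C)C)c2c(=O)cc(C[C@H](O[Si](C)(C)C(C)(C)C)CCCCCCC(=O)O[Si](C)(C)C)oc2c1
F12 | step 9 | (8R)-8-[(tert-butyldimethylsilyl)oxy]-9-(5-hydroxy-7-methoxy-4-oxo-4H-chromen-2-yl)nonanoic acid | COc1cc(O)c2c(=O)cc(C[C@H](O[Si](C)(C)C(C)(C)C)CCCCCCC(=O)O)oc2c1
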